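The route below rests on cutting two bonds of pyran ring B (fused to the acetyl-bearing benzene ring A), C6'–CH(Me) and C3–C4, after replacing the C2 gem-dimethyl carbon by a lactone carbonyl. The feature used is the chain C6'–CH(Me)–C3–C4 with C2 and O1: aryl carbon, β-carbon, α-carbon, formyl carbon, ester carbonyl and phenol oxygen of a salicylaldehyde crotonate. One rhodium-catalysed operation adds the chromenylboronic acid enantioselectively to that crotonate and lets the enolate close the lactone onto the aldehyde, giving the 3-substituted coumarin with the only stereocentre set. The precursor is a 2-formylaryl (E)-crotonate bearing methoxy and MOM-oxy groups, partnered by a 2,6-dimethoxyarylboronic acid that already contains the second chromene.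

Key step: step 7

Assumption: the (1R,4R) enantiomer of the diene ligand is taken to deliver the aryl group to the Si face of the crotonate β-carbon, the face that leads to the target; if a trial on a simple 2-formylaryl crotonate shows the opposite sense, the (1S,4S) ligand is used and nothing else changes.

Locants: chromene numbering throughout, primed locants for the dimethoxychromene unit. The CHMe centre keeps one spatial arrangement from the key step onward; its descriptor is (R) in the coumarin (the lactone carbon outranks the aryl group) and (S) in the chromenes and the target.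

Step 1
Reactants: 1 2,4,6-trihydroxybenzaldehyde
Product: 2 2,6-dihydroxy-4-methoxybenzaldehyde
Conditions: Me2SO4 (1.0 equiv), K2CO3 (1.0 equiv), acetone, 23 → 40 °C
Reagents that add atoms: dimethyl sulfate, COS(=O)(=O)OC
Why: Williamson ether synthesis under stoichiometric control: the 4-hydroxyl, para to the formyl group and free of the hydrogen bond that ties up the ortho hydroxyls, is the most acidic and most nucleophilic and should be methylated first when one equivalent of sulfate is used.

Step 2
Reactants: 2 2,6-dihydroxy-4-methoxybenzaldehyde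
Product: 3 2-hydroxy-4-methoxy-6-(methoxymethoxy)benzaldehyde
Conditions: MOMCl (1.1 equiv), i-Pr2NEt (1.5 equiv), CH2Cl2, 0 °C
Reagents that add atoms: chloromethyl methyl ether, COCCl
Why: Williamson-type MOM ether formation that should stop at the mono-ether, because once one ortho hydroxyl is capped the other is held in a hydrogen bond to the formyl oxygen and is far less reactive.

Step 3
Reactants: 3 2-hydroxy-4-methoxy-6-(methoxymethoxy)benzaldehyde; 4 (E)-but-2-enoyl chloride (crotonyl chloride)
Product: 5 2-formyl-5-methoxy-3-(methoxymethoxy)phenyl (E)-but-2-enoate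
Conditions: NaH (1.05 equiv), THF, 0 °C; then 4, −20 → 0 °C
Reagents that add atoms: none
Why: Nucleophilic acyl substitution of the acid chloride by the preformed sodium phenoxide; the absence of an amine base avoids the vinylketene pathway that would move the double bond out of conjugation, so the (E)-crotonate should be obtained unchanged.

Step 4
Reactants: 6 2-bromo-1,3-dimethoxybenzene
Product: 8 4-bromo-3,5-dimethoxyphenol, via pinacol boronate 7 (not isolated)
Conditions: B2pin2 (0.6 equiv), [Ir(OMe)(cod)]2 (1 mol%), 4,4'-di-tert-butyl-2,2'-bipyridine (2 mol%), THF, 80 °C; then KHSO5 (as 2KHSO5·KHSO4·K2SO4), acetone/H2O, 23 °C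
Reagents that add atoms: bis(pinacolato)diboron, CC1(C)OB(OC1(C)C)B1OC(C)(C)C(C)(C)O1 (boron of 7); potassium peroxymonosulfate, [K+].[O-]S(=O)(=O)OO (hydroxyl oxygen of 8)
Why: Sterically governed iridium-catalysed aromatic C–H borylation takes the only C–H without an ortho substituent (C5, para to bromine) and leaves the C–Br bond alone, and peroxymonosulfate then oxidises the C–B bond to the phenol at the same carbon.

Step 5
Reactants: 8 4-bromo-3,5-dimethoxyphenol; 9 3-methylbut-2-enal (prenal)
Product: 11 6-bromo-5,7-dimethoxy-2,2-dimethyl-2H-chromene, via ortho-quinone methide 10 (not isolated)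
Conditions: 9 (2 equiv), ethylenediammonium diacetate (10 mol%), toluene, 110 °C
Reagents that add atoms: none
Why: Amine-salt-catalysed Knoevenagel-type condensation of the enal at the carbon ortho to the hydroxyl gives ortho-quinone methide 10, which closes by oxa-6π electrocyclisation; the two ortho positions are equivalent, so only one chromene can form.

Step 6
Reactants: 11 6-bromo-5,7-dimethoxy-2,2-dimethyl-2H-chromene
Product: 13 (5,7-dimethoxy-2,2-dimethyl-2H-chromen-6-yl)boronic acid, via aryllithium 12 (not isolated)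
Conditions: n-BuLi (1.05 equiv), THF, −78 °C; B(Oi-Pr)3, −78 → 0 °C; aq. NH4Cl
Reagents that add atoms: n-butyllithium, [Li]CCCC (lithium of 12); triisopropyl borate, CC(C)OB(OC(C)C)OC(C)C; water, O
Why: Bromine–lithium exchange at −78 °C is faster than any deprotonation and fixes the metal at C6, and trapping of 12 with the borate followed by near-neutral hydrolysis (borylation of an aryllithium) should give the boronic acid.

Step 7
Reactants: 5 2-formyl-5-methoxy-3-(methoxymethoxy)phenyl (E)-but-2-enoate; 13 (5,7-dimethoxy-2,2-dimethyl-2H-chromen-6-yl)boronic acid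
Product: 15 3-[(1R)-1-(5,7-dimethoxy-2,2-dimethyl-2H-chromen-6-yl)ethyl]-7-methoxy-5-(methoxymethoxy)-2H-chromen-2-one, via aldol lactone 14 (not isolated)
Conditions: 13 (2.5 equiv), [RhCl(C2H4)2]2 (3 mol%), (1R,4R)-2,5-diphenylbicyclo[2.2.2]octa-2,5-diene (7 mol%), aq. KOH (6 mol%), 1,4-dioxane/H2O (10:1), 50 °C; then DBU (0.2 equiv), 23 °C
Reagents that add atoms: none
Why: Proposed new method: transmetalation of 13 to the Rh–OH species gives an aryl–rhodium complex that inserts the crotonate C=C of 5 with aryl delivery to the β-carbon, and the resulting oxa-π-allyl rhodium enolate adds through its α-carbon to the neighbouring formyl group before it can be protonated, giving the aldolate of 14, which water releases (regenerating Rh–OH) and which loses water by E1cB to the coumarin. The closest known reaction type is the rhodium-catalysed asymmetric conjugate arylation of enones with intramolecular aldol capture of the enolate, together with the known asymmetric arylation of crotonate esters; what is untested is an aryl ester acceptor that carries the aldehyde on its own phenol ring. The lactone ring closes by a 6-(enolendo)-exo-trig aldol addition, C3 to C4. The CHMe stereocentre is set in the insertion step by the chiral diene on rhodium (catalyst control, aryl to the Si face of the β-carbon), and the two transient centres at C3 and C4 are erased by the dehydration. The step needs 1,4- over 1,2-arylation and ring closure over enolate protonation: the formyl group sits between two ortho oxygen substituents on an electron-rich ring and is a poor acceptor for aryl–rhodium, yet it lies within six-membered reach of the enolate carbon, the nearly base-free medium spares the aryl ester, and the α-branched, peri-shielded coumarin product should not be arylated further.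

Step 8
Reactants: 15 3-[(1R)-1-(5,7-dimethoxy-2,2-dimethyl-2H-chromen-6-yl)ethyl]-7-methoxy-5-(methoxymethoxy)-2H-chromen-2-one
Product: 17 6-{(1S)-1-[7-methoxy-5-(methoxymethoxy)-2,2-dimethyl-2H-chromen-3-yl]ethyl}-5,7-dimethoxy-2,2-dimethyl-2H-chromene, via allylic diol 16 (not isolated)
Conditions: MeLi (4 equiv), CeCl3 (4 equiv), THF, −78 → 0 °C; aq. NH4Cl; then pyridinium p-toluenesulfonate (10 mol%), CH2Cl2, 23 °C
Reagents that add atoms: methyllithium, [Li]C
Why: Twofold 1,2-addition of the weakly basic methylcerium reagent to the lactone carbonyl (organometallic addition to an ester) opens the ring to the (Z)-allylic tertiary alcohol 16, whose mild acid ionisation gives an allyl cation, strongly stabilised by ring A, that the ortho phenol captures in a 6-membered cyclodehydration; the CHMe centre is neither deprotonated nor adjacent to a cationic carbon and should be retained.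

Step 9
Reactants: 17 6-{(1S)-1-[7-methoxy-5-(methoxymethoxy)-2,2-dimethyl-2H-chromen-3-yl]ethyl}-5,7-dimethoxy-2,2-dimethyl-2H-chromene
Product: 19 1-{3-[(1S)-1-(5,7-dimethoxy-2,2-dimethyl-2H-chromen-6-yl)ethyl]-7-methoxy-5-(methoxymethoxy)-2,2-dimethyl-2H-chromen-6-yl}ethan-1-one, via aryllithium 18 (not isolated)
Conditions: n-BuLi (1.2 equiv), THF, −20 → 0 °C; MeC(O)N(OMe)Me, −78 → 0 °C; aq. NH4Cl
Reagents that add atoms: n-butyllithium, [Li]CCCC (lithium of 18); N-methoxy-N-methylacetamide, CC(=O)N(C)OC
Why: Directed ortho-metalation with Weinreb ketone synthesis: the MOM ether is the strongest coordinating group present and C6–H lies between it and the 7-methoxy group, so n-BuLi should metalate there in preference to the C8 and C8' positions flanked only by ether oxygens, and the N-methoxy-N-methylamide acylates 18 once because its chelated adduct survives until work-up.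

Step 10
Reactants: 19 1-{3-[(1S)-1-(5,7-dimethoxy-2,2-dimethyl-2H-chromen-6-yl)ethyl]-7-methoxy-5-(methoxymethoxy)-2,2-dimethyl-2H-chromen-6-yl}ethan-1-one
Product: 20 1-{3-[(1S)-1-(5,7-dimethoxy-2,2-dimethyl-2H-chromen-6-yl)ethyl]-5-hydroxy-7-methoxy-2,2-dimethyl-2H-chromen-6-yl}ethan-1-one (CNP0303487.1)
Conditions: HCl (0.5 M in MeOH), THF, 23 °C
Reagents that add atoms: none
Why: Acid-catalysed cleavage of the MOM acetal, made easy by the ortho acetyl group whose carbonyl assists ionisation and then hydrogen-bonds the freed phenol, so that dilute methanolic HCl at room temperature should suffice and leave both chromene rings and the stereocentre untouched.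

Compound list

1 | 2,4,6-trihydroxybenzaldehyde | O=Cc1c(O)cc(O)cc1O | starting material
2 | 2,6-dihydroxy-4-methoxybenzaldehyde | COc1cc(O)c(C=O)c(O)c1 | intermediate
3 | 2-hydroxy-4-methoxy-6-(methoxymethoxy)benzaldehyde | COCOc1cc(OC)cc(O)c1C=O | intermediate
4 | (E)-but-2-enoyl chloride (crotonyl chloride) | C/C=C/C(=O)Cl | starting material
5 | 2-formyl-5-methoxy-3-(methoxymethoxy)phenyl (E)-but-2-enoate | C/C=C/C(=O)Oc1cc(OC)cc(OCOC)c1C=O | intermediate
6 | 2-bromo-1,3-dimethoxybenzene | COc1cccc(OC)c1Br | starting material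
7 | 2-(4-bromo-3,5-dimethoxyphenyl)-4,4,5,5-tetramethyl-1,3,2-dioxaborolane | COc1cc(cc(OC)c1Br)B1OC(C)(C)C(C)(C)O1 | intermediate (not isolated)
8 | 4-bromo-3,5-dimethoxyphenol | COc1cc(O)cc(OC)c1Br | intermediate
9 | 3-methylbut-2-enal (prenal) | CC(C)=CC=O | starting material
10 | 4-bromo-3,5-dimethoxy-6-(3-methylbut-2-en-1-ylidene)cyclohexa-2,4-dien-1-one (ortho-quinone methide, alkene geometry not fixed) | O=C1C=C(OC)C(Br)=C(OC)C1=CC=C(C)C | intermediate (not isolated)
11 | 6-bromo-5,7-dimethoxy-2,2-dimethyl-2H-chromene | COc1cc2c(c(OC)c1Br)C=CC(C)(C)O2 | intermediate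
12 | (5,7-dimethoxy-2,2-dimethyl-2H-chromen-6-yl)lithium | [Li]c1c(OC)cc2c(c1OC)C=CC(C)(C)O2 | intermediate (not isolated)
13 | (5,7-dimethoxy-2,2-dimethyl-2H-chromen-6-yl)boronic acid | OB(O)c1c(OC)cc2c(c1OC)C=CC(C)(C)O2 | intermediate
14 | 3-[(1S)-1-(5,7-dimethoxy-2,2-dimethyl-2H-chromen-6-yl)ethyl]-4-hydroxy-7-methoxy-5-(methoxymethoxy)-3,4-dihydro-2H-chromen-2-one (mixture at C3 and C4) | COc1cc2c(c(OCOC)c1)C(O)C([C@H](C)c1c(OC)cc3c(c1OC)C=CC(C)(C)O3)C(=O)O2 | intermediate (not isolated)
15 | 3-[(1R)-1-(5,7-dimethoxy-2,2-dimethyl-2H-chromen-6-yl)ethyl]-7-methoxy-5-(methoxymethoxy)-2H-chromen-2-one | COc1cc2c(c(OCOC)c1)C=C([C@H](C)c1c(OC)cc3c(c1OC)C=CC(C)(C)O3)C(=O)O2 | intermediate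
16 | 2-{(1Z)-2-[(1S)-1-(5,7-dimethoxy-2,2-dimethyl-2H-chromen-6-yl)ethyl]-3-hydroxy-3-methylbut-1-en-1-yl}-5-methoxy-3-(methoxymethoxy)phenol | COc1cc(O)c(c(OCOC)c1)/C=C(/[C@H](C)c1c(OC)cc3c(c1OC)C=CC(C)(C)O3)C(C)(C)O | intermediate (not isolated)
17 | 6-{(1S)-1-[7-methoxy-5-(methoxymethoxy)-2,2-dimethyl-2H-chromen-3-yl]ethyl}-5,7-dimethoxy-2,2-dimethyl-2H-chromene | COc1cc2c(c(OCOC)c1)C=C([C@H](C)c1c(OC)cc3c(c1OC)C=CC(C)(C)O3)C(C)(C)O2 | intermediate
18 | 6-lithio derivative of 17: {3-[(1S)-1-(5,7-dimethoxy-2,2-dimethyl-2H-chromen-6-yl)ethyl]-7-methoxy-5-(methoxymethoxy)-2,2-dimethyl-2H-chromen-6-yl}lithium | COc1cc2c(c(OCOC)c1[Li])C=C([C@H](C)c1c(OC)cc3c(c1OC)C=CC(C)(C)O3)C(C)(C)O2 | intermediate (not isolated)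
19 | 1-{3-[(1S)-1-(5,7-dimethoxy-2,2-dimethyl-2H-chromen-6-yl)ethyl]-7-methoxy-5-(methoxymethoxy)-2,2-dimethyl-2H-chromen-6-yl}ethan-1-one | COc1cc2c(c(OCOC)c1C(C)=O)C=C([C@H](C)c1c(OC)cc3c(c1OC)C=CC(C)(C)O3)C(C)(C)O2 | intermediate
20 | 1-{3-[(1S)-1-(5,7-dimethoxy-2,2-dimethyl-2H-chromen-6-yl)ethyl]-5-hydroxy-7-methoxy-2,2-dimethyl-2H-chromen-6-yl}ethan-1-one | COc1cc2c(c(O)c1C(C)=O)C=C([C@H](C)c1c(OC)cc3c(c1OC)C=CC(C)(C)O3)C(C)(C)O2 | target

Total step count: 10. Longest linear sequence: 7 steps (steps 1–3 then 7–10; the branch of steps 4–6 then 7–10 is equally long).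

Steps most likely to fail

Step 7. The doubly ortho-substituted aryl group may transmetalate and insert too slowly, so that protodeboronation, hydrolysis of the aryl ester or protonation of the enolate before ring closure takes over. The fallback uses known auxiliary-controlled chemistry; it sets out from bromide 11 (with 4 and 3 as partners) and comes back at coumarin 15. Commercial (4R)-4-phenyl-1,3-oxazolidin-2-one is N-acylated with 4 (n-BuLi, THF, −78 °C) to give (4R)-3-[(2E)-but-2-enoyl]-4-phenyl-1,3-oxazolidin-2-one F1. Bromide 11 is converted with Mg in THF into (5,7-dimethoxy-2,2-dimethyl-2H-chromen-6-yl)magnesium bromide F2. In the presence of CuBr·SMe2, F2 should add to the magnesium-chelated imide on the face away from the phenyl group, which is the Si face of the β-carbon, giving (4R)-3-[(3S)-3-(5,7-dimethoxy-2,2-dimethyl-2H-chromen-6-yl)butanoyl]-4-phenyl-1,3-oxazolidin-2-one F3. LiOH/H2O2 in THF/H2O then releases (3S)-3-(5,7-dimethoxy-2,2-dimethyl-2H-chromen-6-yl)butanoic acid F4. Carbodiimide coupling (EDC, DMAP) with phenol 3 gives 2-formyl-5-methoxy-3-(methoxymethoxy)phenyl (3S)-3-(5,7-dimethoxy-2,2-dimethyl-2H-chromen-6-yl)butanoate F5. K2CO3 in DMF at 80 °C closes and dehydrates F5 by a Perkin-type intramolecular aldol condensation to 15; enolisation at the α-carbon does not touch the β-stereocentre.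

Step 9. Lithiation may stray from C6 to the C8 or C8' positions, or the base may remove the allylic and benzylic CH(Me) proton and erode the enantiomeric purity. The fallback avoids strong base; it sets out from 17 and comes back at the target 20. ZnBr2 and n-PrSH in CH2Cl2 at 0 °C remove the MOM group to give 3-[(1S)-1-(5,7-dimethoxy-2,2-dimethyl-2H-chromen-6-yl)ethyl]-7-methoxy-2,2-dimethyl-2H-chromen-5-ol F6. Magnesium-mediated ortho-formylation (MgCl2, Et3N, paraformaldehyde, MeCN, 80 °C) can only reach C6, the one free position ortho to the hydroxyl, and gives 3-[(1S)-1-(5,7-dimethoxy-2,2-dimethyl-2H-chromen-6-yl)ethyl]-5-hydroxy-7-methoxy-2,2-dimethyl-2H-chromene-6-carbaldehyde F7. MeMgBr (THF, 0 °C) adds to give 3-[(1S)-1-(5,7-dimethoxy-2,2-dimethyl-2H-chromen-6-yl)ethyl]-6-(1-hydroxyethyl)-7-methoxy-2,2-dimethyl-2H-chromen-5-ol F8 as a pair of carbinol epimers, and MnO2 in CH2Cl2 oxidises the benzylic alcohol to 20.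

Step 6. The electron-rich boronic acid with two ortho alkoxy groups may lose boron by protodeboronation during hydrolysis, isolation or storage. The fallback sets out from bromide 11 and comes back at 13, which is then formed only in the flask of step 7. Bromine–lithium exchange (n-BuLi, THF, −78 °C), B(OMe)3 and aqueous KHF2 give the crystalline, storable potassium trifluoro(5,7-dimethoxy-2,2-dimethyl-2H-chromen-6-yl)borate F9. F9 is charged in place of 13 in step 7, where the aqueous dioxane medium hydrolyses it slowly to 13, which is consumed as it is released.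

Further compounds

F1 | step 7 | (4R)-3-[(2E)-but-2-enoyl]-4-phenyl-1,3-oxazolidin-2-one | C/C=C/C(=O)N1[C@H](c2ccccc2)COC1=O
F2 | step 7 | (5,7-dimethoxy-2,2-dimethyl-2H-chromen-6-yl)magnesium bromide | Br[Mg]c1c(OC)cc2c(c1OC)C=CC(C)(C)O2
F3 | step 7 | (4R)-3-[(3S)-3-(5,7-dimethoxy-2,2-dimethyl-2H-chromen-6-yl)butanoyl]-4-phenyl-1,3-oxazolidin-2-one | C[C@@H](CC(=O)N1[C@H](c2ccccc2)COC1=O)c1c(OC)cc2c(c1OC)C=CC(C)(C)O2
F4 | step 7 | (3S)-3-(5,7-dimethoxy-2,2-dimethyl-2H-chromen-6-yl)butanoic acid | C[C@@H](CC(=O)O)c1c(OC)cc2c(c1OC)C=CC(C)(C)O2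
F5 | step 7 | 2-formyl-5-methoxy-3-(methoxymethoxy)phenyl (3S)-3-(5,7-dimethoxy-2,2-dimethyl-2H-chromen-6-yl)butanoate | C[C@@H](CC(=O)Oc1cc(OC)cc(OCOC)c1C=O)c1c(OC)cc2c(c1OC)C=CC(C)(C)O2
F6 | step 9 | 3-[(1S)-1-(5,7-dimethoxy-2,2-dimethyl-2H-chromen-6-yl)ethyl]-7-methoxy-2,2-dimethyl-2H-chromen-5-ol | COc1cc2c(c(O)c1)C=C([C@H](C)c1c(OC)cc3c(c1OC)C=CC(C)(C)O3)C(C)(C)O2
F7 | step 9 | 3-[(1S)-1-(5,7-dimethoxy-2,2-dimethyl-2H-chromen-6-yl)ethyl]-5-hydroxy-7-methoxy-2,2-dimethyl-2H-chromene-6-carbaldehyde | COc1cc2c(c(O)c1C=O)C=C([C@H](C)c1c(OC)cc3c(c1OC)C=CC(C)(C)O3)C(C)(C)O2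
F8 | step 9 | 3-[(1S)-1-(5,7-dimethoxy-2,2-dimethyl-2H-chromen-6-yl)ethyl]-6-(1-hydroxyethyl)-7-methoxy-2,2-dimethyl-2H-chromen-5-ol (both carbinol epimers) | COc1cc2c(c(O)c1C(C)O)C=C([C@H](C)c1c(OC)cc3c(c1OC)C=CC(C)(C)O3)C(C)(C)O2
F9 | step 6 | potassium trifluoro(5,7-dimethoxy-2,2-dimethyl-2H-chromen-6-yl)borate | [K+].F[B-](F)(F)c1c(OC)cc2c(c1OC)C=CC(C)(C)O2
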